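All runs were computed for substances that don't exist, noise included.

**Spring count.** The spring run ends at 4.00 h with 5.9 % of its free monomer in chains. Dividing that monomer by the initiator charged gives 7.18 units per initiator. I call this the turnover count. It equals the average chain length (the number-average degree of polymerisation) provided each initiator begins one chain, which the runs do not show. The dusk run gives 4.14.

| setting | spring | dusk | alpha | theta |
|---|---|---|---|---|
| free monomer | 0.056 M | 0.056 M | 0.056 M | 0.056 M |
| protic impurity | 0.028 M | 0.028 M | 0.0280 M | 0.0280 M |
| initiator | 0.46 mM | 1.8 mM | 0.36 mM | 1.5 mM |
| remark | run made earlier | run made earlier |  |  |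
| time |  |  | 4.0 h | 4.0 h |

- spring (time / h: monomer in chains / %, free monomer / %): 0.333: 6.1, 48.7; 0.500: 8.1, 38.6; 0.667: 9.9, 27.4; 1.00: 13.2, 15.9; 1.50: 13.0, 8.8; 2.50: 10.0, 2.4; 4.00: 5.9, 2.8
- dusk (time / h: monomer in chains / %, free monomer / %): 0.333: 21.1, 39.2; 0.500: 27.5, 24.2; 0.667: 29.4, 16.7; 1.00: 28.5, 9.2; 1.50: 30.0, 6.9; 2.50: 23.8, 3.5; 4.00: 13.3, 4.9

(readings scatter by 1 percentage point)

- which of the two ends with the longer chains by the average number of monomer units in a chain (chains begun, living or dead) ("neither" if they lie within 10 %) (alpha / theta / neither)
- average number of monomer units in a chain (chains begun, living or dead) at the end, alpha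
- average number of monomer units in a chain (chains begun, living or dead) at the end, theta

- the average divides the monomer in chains by the number of chains begun, living and dead together
- the earlier runs do not show the number of chains; that part of a forecast is a guess

**Question reversed.** For theta to tie with alpha, the count must stay level as initiator changes, so monomer in chains must grow in step with initiator. Theta holds 4.17 times the initiator of alpha. From spring to dusk, initiator grows 3.91 times, but final monomer in chains grows 2.25 times. The spring count is therefore 1.74 times the dusk count, well outside the 10 % margin for a tie. The weak point is the scatter of 1 percentage point on a reading of 5.9 %.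

**My reckoning.** I take the count as a power of the initiator charge, with exponent −0.404. This gives 7.93 for alpha and 4.45 for theta. Alpha's figure is a slight extrapolation, since its charge lies below spring's.

**The forecast.** The forecast names alpha, with 8.5 and 4.8, both a little above my figures: “The number of chains is a guess, but the ratio of about 1.8 favours alpha.”

**The result.** The longer chains are in alpha, with 4.53 units per chain in theta. In alpha the living end stands at 3.60 × 10⁻⁴ M, equal to its initiator charge, and the division that gave spring 7.18 gives alpha 8.01.

    free monomer + initiator → living end + monomer in chains (k = 0.111 /M/s)
    free monomer + living end → monomer in chains + living end, rate k2*[living end]*[free monomer] (k = 0.210 /M/s)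
    monomer in chains + living end → free monomer + living end, rate k3*[living end] as long as [monomer in chains] is above zero (k = 0.00117 /s)
    free monomer → uncatalysed product (k = 2.44 × 10⁻⁴ /s)
    protic impurity + free monomer → quenched substrate (k = 0.0131 /M/s)

**A passing value.** In theta, each step taken net, monomer in chains is made 2.49 times as fast as it is used up at 0.543 h, but at 4.00 h the rate of making is 0.480 of the rate of use, so the count of theta is falling at the asked time. Left until 10 h, theta holds 0 % monomer in chains and 2.48 × 10⁻⁵ units per chain.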